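**Retrosynthetic overview**
- Feature: ring A is fully substituted. Its four adjacent oxygen-bearing carbons C5–C8 (vicinal methoxyls on C6/C7) map onto the C4O4 core of dimethyl squarate. Its last two carbons, C4a=C8a with O1 on C8a, are the enol ether double bond of a dihydropyran (ring C).
- Ring A: disconnect C4a–C5 (6π closure of a dienylketene released by 4π opening of a cyclobutenone) and C8–C8a (C8a vinyllithium plus a squarate carbonyl).
- The carbinol oxygen is methylated in the addition flask. The ring expansion then delivers C8–OMe and a free C5–OH already differentiated, so no methylation/demethylation pair is needed on the racemisable flavanone.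
- Ring C: disconnect C2–C3 and O1–C8a by an enantioselective hetero-Diels–Alder reaction of the O-silylated ring B aldehyde with a 1-methoxy-3-silyloxydiene. This sets C2; C4 is carried as a cis silyl ether and is oxidised last.
- Ring order: B (bought), C (step 2), A (step 6).

Key step: step 6

Remark: flavanone numbering (O1, C2, C3, C4, C4a, C5–C8, C8a; ring B primed) is used for all intermediates.

Assumption: the (S,S) catalyst is specified from the sense of induction known for benzaldehyde with this catalyst family. The configuration is to be confirmed by MTPA ester analysis of the C4 carbinol from step 3, and the mirror-image catalyst is used if the sense is reversed.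

**Step 1**
Reactants: 1 2-hydroxy-6-methoxybenzaldehyde
Product: 2 2-methoxy-6-(triisopropylsilyloxy)benzaldehyde
Conditions: TIPSCl, imidazole, DMAP (cat.), DMF, rt
Reagents that add atoms: triisopropylsilyl chloride (TIPSCl), CC(C)[Si](Cl)(C(C)C)C(C)C
Why: Phenol silylation (substitution at silicon, imidazole catalysis); the bulky TIPS ether masks the acidic OH, should survive Lewis acid, hydride and t-BuLi, does not direct ortho-lithiation and has no Si–CH3 group.

**Step 2**
Reactants: 2 2-methoxy-6-(triisopropylsilyloxy)benzaldehyde; 3 (E)-1-methoxy-3-(trimethylsilyloxy)buta-1,3-diene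
Product: 5 (S)-2-[2-methoxy-6-(triisopropylsilyloxy)phenyl]-2,3-dihydro-4H-pyran-4-one, via silyl enol ether cycloadduct 4 (not isolated)
Conditions: (S,S)-(salen)CrBF4 (5 mol %; salen = dianion of N,N'-bis(3,5-di-tert-butylsalicylidene)cyclohexane-1,2-diamine), 4 Å MS, t-BuOMe, −30 °C to rt; then TFA (cat.), CH2Cl2, 0 °C
Reagents that add atoms: none
Why: Catalytic enantioselective hetero-Diels–Alder reaction of the aldehyde C=O forms C2–C3 and O1–C8a, acid then expels methanol and the silyl group, and C2 is set by the chiral salen ligand, which shields one face of the chromium-bound aldehyde.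

**Step 3**
Reactants: 5 (S)-2-[2-methoxy-6-(triisopropylsilyloxy)phenyl]-2,3-dihydro-4H-pyran-4-one
Product: 6 (2S,4S)-2-[2-methoxy-6-(triisopropylsilyloxy)phenyl]-3,4-dihydro-2H-pyran-4-ol
Conditions: NaBH4, CeCl3·7H2O, MeOH–CH2Cl2, −78 °C
Reagents that add atoms: none
Why: Luche reduction gives 1,2-selective hydride delivery, with axial attack on the half-chair that holds the aryl group equatorial, so the C4 carbinol should be equatorial and cis to the aryl group (4S); this centre is only a placeholder for the later ketone.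

**Step 4**
Reactants: 6 (2S,4S)-2-[2-methoxy-6-(triisopropylsilyloxy)phenyl]-3,4-dihydro-2H-pyran-4-ol
Product: 7 (2S,4S)-4-(tert-butyldimethylsilyloxy)-2-[2-methoxy-6-(triisopropylsilyloxy)phenyl]-3,4-dihydro-2H-pyran
Conditions: TBSCl, imidazole, DMF, rt
Reagents that add atoms: tert-butyldimethylsilyl chloride (TBSCl), CC(C)(C)[Si](C)(C)Cl
Why: Silyl ether formation masks the allylic alcohol against t-BuLi, and the imidazole-buffered medium avoids Ferrier-type ionisation of the allylic enol ether.

**Step 5**
Reactants: 7 (2S,4S)-4-(tert-butyldimethylsilyloxy)-2-[2-methoxy-6-(triisopropylsilyloxy)phenyl]-3,4-dihydro-2H-pyran; 8 dimethyl squarate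
Product: 11 2,3,4-trimethoxy-4-{(2S,4S)-4-(tert-butyldimethylsilyloxy)-2-[2-methoxy-6-(triisopropylsilyloxy)phenyl]-3,4-dihydro-2H-pyran-6-yl}cyclobut-2-en-1-one (both epimers at the quaternary carbon), via vinyllithium 9 (not isolated), via lithium alkoxide 10 (not isolated)
Conditions: t-BuLi (1.8 equiv), THF–pentane, −78 to 0 °C; then 8 (1.3 equiv), THF, −78 °C; then MeOTf, −78 to 0 °C
Reagents that add atoms: methyl trifluoromethanesulfonate (MeOTf), COS(=O)(=O)C(F)(F)F
Why: α-Lithiation of a cyclic enol ether, as practised on silyl-protected glycals, takes the vinylic C8a–H next to O1 (on ring B the TIPS ether does not direct, the lone methoxy group directs only weakly at low temperature, and the C2–H is held in the arene plane by the two ortho substituents), 1,2-addition of 9 to one of the two equivalent squarate carbonyls forms C8–C8a, and O-alkylation of alkoxide 10 with methyl triflate installs the future C8 methyl ether; the new quaternary centre forms unselectively, which does not matter because step 6 destroys it.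

**Step 6**
Reactants: 11 2,3,4-trimethoxy-4-{(2S,4S)-4-(tert-butyldimethylsilyloxy)-2-[2-methoxy-6-(triisopropylsilyloxy)phenyl]-3,4-dihydro-2H-pyran-6-yl}cyclobut-2-en-1-one
Product: 14 (2S,4S)-4-(tert-butyldimethylsilyloxy)-6,7,8-trimethoxy-2-[2-methoxy-6-(triisopropylsilyloxy)phenyl]chroman-5-ol, via dienylketene 12 (not isolated), via cyclohexadienone 13 (not isolated)
Conditions: PhMe (degassed, dilute), 110 °C, Ar
Reagents that add atoms: none
Why: Moore rearrangement: heat breaks the C(=O)–C(OMe) bond of the cyclobutenone by conrotatory 4π electrocyclic opening to dienylketene 12, the ketene carbon (future C5) bonds to C4a in a disrotatory 6π electrocyclisation to cyclohexadienone 13, and transfer of the C4a hydrogen to oxygen aromatises it to phenol 14. The closest known reaction type is the thermal ring expansion of squarate-derived 4-alkenyl-4-hydroxy- or 4-alkoxycyclobutenones to hydroquinones and their monoethers. Ring A closes as a six-membered carbocycle by the 6π electrocyclisation (one new skeletal bond, C4a–C5), the C8–C8a bond having been made in step 5. The selectivity needed is torquoselectivity: the donor methoxy group on the breaking carbon rotates outward, as is inherent to 4-oxygenated cyclobutenones, so the dihydropyranyl group turns inward next to the ketene and both epimers of 11 converge. No lasting stereocentre forms (C4a of 13 is lost on aromatisation), and C2 and C4 are spectators under the neutral conditions. Because the former carbinol oxygen carries methyl, C8 emerges as OMe and only the ketene oxygen appears as the free C5 phenol, and no hydroxyl is present that could trap the ketene as a butenolide.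

**Step 7**
Reactants: 14 (2S,4S)-4-(tert-butyldimethylsilyloxy)-6,7,8-trimethoxy-2-[2-methoxy-6-(triisopropylsilyloxy)phenyl]chroman-5-ol
Product: 15 (2S,4S)-2-(2-hydroxy-6-methoxyphenyl)-6,7,8-trimethoxychroman-4,5-diol
Conditions: Bu4NF–AcOH (1:1, 3 equiv), THF, 0 °C to rt
Reagents that add atoms: none
Why: Fluoride-induced cleavage of both silyl ethers, buffered with acetic acid so that no free phenoxide can open ring C at C2–O1 through a quinone methide, and free of strong acid so that the ionisable C4 benzylic carbinol is kept.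

**Step 8**
Reactants: 15 (2S,4S)-2-(2-hydroxy-6-methoxyphenyl)-6,7,8-trimethoxychroman-4,5-diol
Product: 16 (S)-5-hydroxy-2-(2-hydroxy-6-methoxyphenyl)-6,7,8-trimethoxychroman-4-one (CNP0215836.1)
Conditions: activated MnO2 (excess), CH2Cl2, rt
Reagents that add atoms: none
Why: Benzylic alcohol oxidation with MnO2 under neutral heterogeneous conditions; the carbinol is activated by electron-rich ring A, the ketone formed is hydrogen-bonded to C5–OH and deactivates ring A towards further oxidation, and no acid or base is present that could racemise C2 through the chalcone.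

**Compound list**
1 | 2-hydroxy-6-methoxybenzaldehyde | COc1cccc(O)c1C=O | starting material
2 | 2-methoxy-6-(triisopropylsilyloxy)benzaldehyde | COc1cccc(O[Si](C(C)C)(C(C)C)C(C)C)c1C=O | intermediate
3 | (E)-1-methoxy-3-(trimethylsilyloxy)buta-1,3-diene | CO/C=C/C(=C)O[Si](C)(C)C | starting material
4 | (2S)-6-methoxy-2-[2-methoxy-6-(triisopropylsilyloxy)phenyl]-4-(trimethylsilyloxy)-3,6-dihydro-2H-pyran (acetal centre undefined) | COc1cccc(O[Si](C(C)C)(C(C)C)C(C)C)c1[C@@H]1CC(O[Si](C)(C)C)=CC(OC)O1 | intermediate
5 | (S)-2-[2-methoxy-6-(triisopropylsilyloxy)phenyl]-2,3-dihydro-4H-pyran-4-one | COc1cccc(O[Si](C(C)C)(C(C)C)C(C)C)c1[C@@H]1CC(=O)C=CO1 | intermediate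
6 | (2S,4S)-2-[2-methoxy-6-(triisopropylsilyloxy)phenyl]-3,4-dihydro-2H-pyran-4-ol | COc1cccc(O[Si](C(C)C)(C(C)C)C(C)C)c1[C@@H]1C[C@H](O)C=CO1 | intermediate
7 | (2S,4S)-4-(tert-butyldimethylsilyloxy)-2-[2-methoxy-6-(triisopropylsilyloxy)phenyl]-3,4-dihydro-2H-pyran | COc1cccc(O[Si](C(C)C)(C(C)C)C(C)C)c1[C@@H]1C[C@H](O[Si](C)(C)C(C)(C)C)C=CO1 | intermediate
8 | dimethyl squarate | COC1=C(OC)C(=O)C1=O | starting material
9 | C8a-lithio derivative of 7 (vinyllithium) | COc1cccc(O[Si](C(C)C)(C(C)C)C(C)C)c1[C@@H]1C[C@H](O[Si](C)(C)C(C)(C)C)C=C([Li])O1 | intermediate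
10 | lithium alkoxide of the 4-hydroxy-2,3-dimethoxy-4-(dihydropyran-6-yl)cyclobutenone (both epimers) | COc1cccc(O[Si](C(C)C)(C(C)C)C(C)C)c1[C@@H]1C[C@H](O[Si](C)(C)C(C)(C)C)C=C(O1)C1(O[Li])C(OC)=C(OC)C1=O | intermediate
11 | 2,3,4-trimethoxy-4-{(2S,4S)-4-(tert-butyldimethylsilyloxy)-2-[2-methoxy-6-(triisopropylsilyloxy)phenyl]-3,4-dihydro-2H-pyran-6-yl}cyclobut-2-en-1-one (both epimers) | COc1cccc(O[Si](C(C)C)(C(C)C)C(C)C)c1[C@@H]1C[C@H](O[Si](C)(C)C(C)(C)C)C=C(O1)C1(OC)C(OC)=C(OC)C1=O | intermediate
12 | (3Z)-2,3,4-trimethoxy-4-(dihydropyran-6-yl)buta-1,3-dien-1-one (dienylketene, pyranyl group inward) | COc1cccc(O[Si](C(C)C)(C(C)C)C(C)C)c1[C@@H]1C[C@H](O[Si](C)(C)C(C)(C)C)C=C(O1)\C(OC)=C(OC)/C(OC)=C=O | intermediate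
13 | 4a-H-cyclohexa-2,4-dienone from 6π closure (C4a undefined) | COc1cccc(O[Si](C(C)C)(C(C)C)C(C)C)c1[C@@H]1C[C@H](O[Si](C)(C)C(C)(C)C)C2C(=O)C(OC)=C(OC)C(OC)=C2O1 | intermediate
14 | (2S,4S)-4-(tert-butyldimethylsilyloxy)-6,7,8-trimethoxy-2-[2-methoxy-6-(triisopropylsilyloxy)phenyl]chroman-5-ol | COc1cccc(O[Si](C(C)C)(C(C)C)C(C)C)c1[C@@H]1C[C@H](O[Si](C)(C)C(C)(C)C)c2c(O)c(OC)c(OC)c(OC)c2O1 | intermediate
15 | (2S,4S)-2-(2-hydroxy-6-methoxyphenyl)-6,7,8-trimethoxychroman-4,5-diol | COc1cccc(O)c1[C@@H]1C[C@H](O)c2c(O)c(OC)c(OC)c(OC)c2O1 | intermediate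
16 | (S)-5-hydroxy-2-(2-hydroxy-6-methoxyphenyl)-6,7,8-trimethoxychroman-4-one | COc1cccc(O)c1[C@@H]1CC(=O)c2c(O)c(OC)c(OC)c(OC)c2O1 | target

**Step count**
- Total step count: 8.
- Longest linear sequence: 8 steps (from 1).

**Steps most likely to fail**

1. **Step 5.**
   - Risk: the metalation may not be site-selective. Deprotonation ortho to the ring B methoxy group, at the benzylic C2–H (which would also erode the stereocentre) or on a Si–CH3 group can compete with removal of the C8a–H. Base left over would add to the squarate.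
   - Fallback: C8a is acidified instead of forced. Setting out from 7, benzenesulfinic acid is added across the enol ether (CH2Cl2, rt) to give the anomeric sulfone F1.
   - n-BuLi at −78 °C then removes only the C8a–H flanked by the sulfonyl group and O1. The carbanion is added to 8 and the alkoxide is methylated with MeOTf to give the tertiary sulfone adduct F2.
   - On warming with Et3N this loses benzenesulfinic acid towards C4a, the only neighbouring C–H, and the route is rejoined at 11.

2. **Step 2.**
   - Risk: the aldehyde is doubly ortho-substituted and electron-rich, so slow cycloaddition and poor facial selectivity at the crowded chromium centre are the likely failure.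
   - Fallback: induction is replaced by resolution. Setting out from 2 and 3, cyclocondensation with BF3·OEt2 (Et2O, −78 °C) followed by TFA gives the racemic dihydropyranone F3.
   - This is separated by preparative chromatography on a chiral stationary phase into 5 and the (R)-dihydropyranone F4, which is set aside. The route is rejoined at 5.

3. **Step 8.**
   - Risk: two processes may outrun the carbinol oxidation. One is oxidation of the electron-rich C5 phenol, with oxidative loss of the C8 methyl group towards a quinone. The other is ionisation of the ortho-hydroxybenzylic carbinol during handling.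
   - Fallback: the phenol is masked first, which is possible now that no organolithium step remains. Setting out from 14, BnBr/K2CO3 in acetone gives the C5 benzyl ether F5.
   - Bu4NF–AcOH then gives the 5-O-benzyl flavan-4-ol F6, and MnO2 in CH2Cl2 gives the 5-O-benzyl flavanone F7.
   - Neutral hydrogenolysis (H2, Pd/C, EtOAc) rejoins the route at 16. Any 2'-phenol set free and benzylated along the way would be released in the same hydrogenolysis.

**Further compounds**
F1 | step 5 | (2S,4S)-4-(tert-butyldimethylsilyloxy)-2-[2-methoxy-6-(triisopropylsilyloxy)phenyl]-6-(phenylsulfonyl)tetrahydropyran (epimers at the sulfonyl carbon) | COc1cccc(O[Si](C(C)C)(C(C)C)C(C)C)c1[C@@H]1C[C@H](O[Si](C)(C)C(C)(C)C)CC(O1)S(=O)(=O)c1ccccc1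
F2 | step 5 | 2,3,4-trimethoxy-4-[C8a-(phenylsulfonyl)tetrahydropyranyl]cyclobut-2-en-1-one adduct of F1 (2S,4S in flavanone numbering; epimers at both quaternary carbons) | COc1cccc(O[Si](C(C)C)(C(C)C)C(C)C)c1[C@@H]1C[C@H](O[Si](C)(C)C(C)(C)C)CC(O1)(S(=O)(=O)c1ccccc1)C1(OC)C(OC)=C(OC)C1=O
F3 | step 2 | racemic 2-[2-methoxy-6-(triisopropylsilyloxy)phenyl]-2,3-dihydro-4H-pyran-4-one | COc1cccc(O[Si](C(C)C)(C(C)C)C(C)C)c1C1CC(=O)C=CO1
F4 | step 2 | (R)-2-[2-methoxy-6-(triisopropylsilyloxy)phenyl]-2,3-dihydro-4H-pyran-4-one | COc1cccc(O[Si](C(C)C)(C(C)C)C(C)C)c1[C@H]1CC(=O)C=CO1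
F5 | step 8 | (2S,4S)-5-benzyloxy-4-(tert-butyldimethylsilyloxy)-6,7,8-trimethoxy-2-[2-methoxy-6-(triisopropylsilyloxy)phenyl]chroman | COc1cccc(O[Si](C(C)C)(C(C)C)C(C)C)c1[C@@H]1C[C@H](O[Si](C)(C)C(C)(C)C)c2c(OCc3ccccc3)c(OC)c(OC)c(OC)c2O1
F6 | step 8 | (2S,4S)-5-benzyloxy-2-(2-hydroxy-6-methoxyphenyl)-6,7,8-trimethoxychroman-4-ol | COc1cccc(O)c1[C@@H]1C[C@H](O)c2c(OCc3ccccc3)c(OC)c(OC)c(OC)c2O1
F7 | step 8 | (S)-5-benzyloxy-2-(2-hydroxy-6-methoxyphenyl)-6,7,8-trimethoxychroman-4-one | COc1cccc(O)c1[C@@H]1CC(=O)c2c(OCc3ccccc3)c(OC)c(OC)c(OC)c2O1
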